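**Assumption:** the proline aldol of 6 proceeds through a chair transition state with the acetal-bearing carbon equatorial, so D-proline gives the ketol whose C4/C5 arrangement matches the target. The target's trans-2,6-dimethoxy arrangement is taken to be the thermodynamically accessible acetal diastereomer.

## Retrosynthetic overview
1. Xenibecin is the cyclic bis-methyl acetal of a 1,5-dialdehyde. It comes from acid/MeOH isomerisation of an acetal-aldehyde, whose dienyl side chain is built by aldol/dehydration with (E)-4-oxopent-2-enal (from ring-opened 2-methylfuran) followed by MeLi.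
2. The (E)-trisubstituted cyclononene with exocyclic methylene comes from Grob fragmentation of a 6/5 hydrindane (a ring-fusion bond is cleaved), then Petasis methylenation.
3. The hydrindane comes from a desymmetrising proline aldol of a triketone made from 2-methylcyclopentane-1,3-dione and an acetal-bearing vinyl ketone. The C5 ketone becomes CH–CH2CO2Me by HWE and conjugate reduction.
4. Ring order: cyclopentane (from the starting dione), cyclohexane (aldol), nine-membered ring (fragmentation), tetrahydropyran (final acetalisation).

## Route

**Step 1**
Reactants: 1, 2-methylfuran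
Product: 2, (E)-4-oxopent-2-enal
Conditions: (i) NBS, pyridine, NaHCO3, THF/H2O, −20 °C; (ii) I2 (cat.), CH2Cl2, rt
Reagents that add atoms: water (adds O), O
Why: oxidative furan ring-opening (Kobayashi-type) destroys the aromatic ring to give the (Z)-4-oxoenal, which iodine isomerises to the E isomer; this supplies the C5 side-chain unit, with its methyl ketone as the future CMe2OH.

**Step 2**
Reactants: 3, 4,4-dimethoxybutan-2-one
Product: 4, 1,1-dimethoxypent-4-en-3-one
Conditions: LDA, THF, −78 °C; then CH2=NMe2+ I−; then MeI, NaHCO3, MeOH, 0 °C to rt
Reagents that add atoms: Eschenmoser's salt (adds CH2), C=[N+](C)C.[I-]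
Why: kinetic enolisation at the methyl group followed by Mannich reaction and quaternisation/elimination (Hofmann-type) gives the vinyl ketone without touching the acetal.

**Step 3**
Reactants: 4; 5, 2-methylcyclopentane-1,3-dione
Product: 6, 2-(5,5-dimethoxy-3-oxopentyl)-2-methylcyclopentane-1,3-dione (prochiral, achiral)
Conditions: H2O, Et3N (cat.), rt
Reagents that add atoms: none
Why: Michael addition of the dione C2 to the vinyl ketone creates the quaternary carbon that carries the symmetry-breaking step.

**Step 4**
Reactants: 6
Product: 7, (3aR,4R,7aR)-4-(dimethoxymethyl)-3a-hydroxy-7a-methylhexahydro-1H-indene-1,5(4H)-dione (cis-fused, OH/Me cis, CH(OMe)2 cis to OH)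
Conditions: D-proline (10 mol %), DMF, rt
Reagents that add atoms: none
Why: enamine aldol onto one of the two enantiotopic ring carbonyls breaks the dione's symmetry (Hajos–Parrish/Wieland–Miescher type) and sets C3a/C7a, while C4 goes equatorial. Proposed new method: the α-acetal-substituted enamine has not been used in this desymmetrisation, but a substituted analogue (ethyl vinyl ketone giving the 4-methyl ketol) is a close precedent; the β-OMe on the enamine could eliminate, which a cold, dilute run should minimise.

**Step 5**
Reactants: 7
Product: 8, C3a triethylsilyl ether of 7 (stereochemistry unchanged)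
Conditions: TESOTf, 2,6-lutidine, CH2Cl2, −78 to −40 °C
Reagents that add atoms: TESOTf, CC[Si](CC)(CC)OS(=O)(=O)C(F)(F)F
Why: masking the tertiary aldol OH prevents retro-aldol and dehydration in the basic steps that follow (silyl protection).

**Step 6**
Reactants: 8
Product: 9, methyl 2-[C5-ylidene]acetate (exocyclic enoate, E/Z mixture; C1 ketone untouched)
Conditions: (EtO)2P(O)CH2CO2Me, NaH, THF, 0 to 40 °C
Reagents that add atoms: methyl diethylphosphonoacetate, CCOP(=O)(OCC)CC(=O)OC
Why: HWE olefination occurs at the accessible cyclohexanone C5, while the C1 ketone next to the quaternary carbon is too hindered.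

**Step 7**
Reactants: 9
Product: 10, C1 secondary alcohol (hydride delivered anti to the angular methyl)
Conditions: NaBH4, MeOH/CH2Cl2, −20 °C
Reagents that add atoms: none
Why: chemoselective ketone reduction (the enoate and silyl ether are inert) sets the C1 carbinol configuration required for the antiperiplanar fragmentation.

**Step 8**
Reactants: 10
Product: 11, saturated methyl ester (new C5 centre with CH2CO2Me equatorial, trans to the C4 acetal substituent)
Conditions: Mg, MeOH, 0 °C to rt
Reagents that add atoms: none
Why: Mg/MeOH conjugate reduction proceeds via a β-carbanion that is protonated axially, giving the trans-diequatorial arrangement that becomes the trans ring fusion; this is the only step that sets C2' of the target.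

**Step 9**
Reactants: 11
Product: 12, C1 mesylate
Conditions: MsCl, Et3N, DMAP (cat.), CH2Cl2, 0 °C
Reagents that add atoms: methanesulfonyl chloride, CS(=O)(=O)Cl
Why: converts the C1 alcohol into the leaving group of a 1,3-diol monosulfonate (Grob precursor).

**Step 10**
Reactants: 12
Product: 13, methyl 2-[(E)-9-(dimethoxymethyl)-5-methyl-1-oxocyclonon-4-en-8-yl]acetate (C12/C2' as in the target, E ring alkene)
Conditions: TBAF, THF, 0 to 35 °C
Reagents that add atoms: none
Why: fluoride unmasks the tertiary alkoxide, which drives Grob fragmentation of the C3a–C7a ring-fusion bond anti to the C1–OMs bond; the 6/5 system opens to the nine-membered ring with the E trisubstituted alkene, and chirality is relayed to C4/C5 while the quaternary centres are destroyed. Proposed new method: mechanistic reasoning is antiperiplanar alkoxide-push/sulfonate-pull fragmentation in a chair-like alkoxide, closest known reaction being Wieland–Miescher ketol Grob fragmentation to (E)-cyclodecenones in germacrane work; the risks are β-elimination of MeOH from the new β-methoxy ketone and E/Z leakage.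

**Step 11**
Reactants: 13
Product: 14, exocyclic-methylene nine-membered ring ester
Conditions: Cp2TiMe2, toluene, 70 °C, dark
Reagents that add atoms: dimethyltitanocene (adds CH2), C[Ti](C)(C1C=CC=C1)C1C=CC=C1
Why: Petasis methylenation of the ring ketone is non-basic, so the adjacent C12 stereocentre does not epimerise and the ester and acetal survive.

**Step 12**
Reactants: 14; 2
Product: 15, β-hydroxy ester aldol adduct (new centres at C3' and the carbinol are destroyed in Step 13)
Conditions: LDA, THF, −78 °C; then 2
Reagents that add atoms: none
Why: the ester enolate adds 1,2 to the aldehyde of the enal (aldol reaction), which is far more electrophilic than the ketone.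

**Step 13**
Reactants: 15
Product: 16, (2E,4E)-dienoate methyl ketone (ester trans to the vinyl group)
Conditions: MsCl, Et3N, CH2Cl2, 0 °C; then DBU, rt
Reagents that add atoms: none
Why: mesylation then E1cB elimination gives the thermodynamically preferred E trisubstituted enoate, whose geometry matches the target.

**Step 14**
Reactants: 16
Product: 17, tertiary carbinol dienoate (CMe2OH side chain)
Conditions: MeLi, CeCl3, THF, −78 °C
Reagents that add atoms: methyllithium, [Li]C
Why: organocerium 1,2-addition is selective for the methyl ketone over the ester and avoids conjugate addition.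

**Step 15**
Reactants: 17
Product: 18, allylic alcohol (ester reduced to CH2OH)
Conditions: DIBAL-H (2.5 equiv), toluene, −78 to −20 °C
Reagents that add atoms: none
Why: hydride reduction of the ester leaves the acetal, dienes and tertiary alcohol intact.

**Step 16**
Reactants: 18
Product: 19, acetal-aldehyde (α-alkylidene enal, free tertiary alcohol)
Conditions: MnO2 (activated), CH2Cl2, rt
Reagents that add atoms: none
Why: MnO2 oxidises only the allylic, dienyl primary alcohol and leaves the tertiary alcohol alone.

**Step 17**
Reactants: 19
Product: 20, xenibecin
Conditions: CSA (10 mol %), MeOH, 0 to 25 °C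
Reagents that add atoms: none net (methanol is the solvent and shuttles OMe groups; 19 and 20 are isomers)
Why: acid ionises the dimethyl acetal to an oxocarbenium, the aldehyde oxygen closes the tetrahydropyran, and methanol traps the second oxocarbenium, so the two acetal centres equilibrate anomerically. Proposed new method: mechanistic reasoning is oxocarbenium/acetal exchange to the cyclic bis-acetal under thermodynamic control, closest known reaction being glutaraldehyde-to-2,6-dialkoxytetrahydropyran acetalisation; minor acetal diastereomers are removed by HPLC.

## Compound list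
1 | 2-methylfuran | Cc1ccco1 | starting material
2 | (E)-4-oxopent-2-enal | CC(=O)/C=C/C=O | intermediate (building block)
3 | 4,4-dimethoxybutan-2-one | CC(=O)CC(OC)OC | starting material
4 | 1,1-dimethoxypent-4-en-3-one | C=CC(=O)CC(OC)OC | intermediate (building block)
5 | 2-methylcyclopentane-1,3-dione | CC1C(=O)CCC1=O | starting material
6 | triketone | CC1(CCC(=O)CC(OC)OC)C(=O)CCC1=O | intermediate
7 | ketol | COC(OC)[C@@H]1C(=O)CC[C@@]2(C)C(=O)CC[C@@]12O | intermediate
8 | TES ether | COC(OC)[C@@H]1C(=O)CC[C@@]2(C)C(=O)CC[C@@]12O[Si](CC)(CC)CC | intermediate
9 | enoate | COC(OC)[C@@H]1C(=CC(=O)OC)CC[C@@]2(C)C(=O)CC[C@@]12O[Si](CC)(CC)CC | intermediate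
10 | C1 alcohol | COC(OC)[C@@H]1C(=CC(=O)OC)CC[C@@]2(C)[C@H](O)CC[C@@]12O[Si](CC)(CC)CC | intermediate
11 | saturated ester | COC(OC)[C@@H]1[C@@H](CC(=O)OC)CC[C@@]2(C)[C@H](O)CC[C@@]12O[Si](CC)(CC)CC | intermediate
12 | mesylate | COC(OC)[C@@H]1[C@@H](CC(=O)OC)CC[C@@]2(C)[C@H](OS(C)(=O)=O)CC[C@@]12O[Si](CC)(CC)CC | intermediate
13 | cyclononenone | O=C1CC/C=C(\C)CC[C@H](CC(=O)OC)[C@H]1C(OC)OC | intermediate
14 | methylene ester | C=C1CC/C=C(\C)CC[C@H](CC(=O)OC)[C@H]1C(OC)OC | intermediate
15 | aldol adduct | C=C1CC/C=C(\C)CC[C@H](C(C(=O)OC)C(O)/C=C/C(C)=O)[C@H]1C(OC)OC | intermediate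
16 | dienoate ketone | C=C1CC/C=C(\C)CC[C@H](/C(C(=O)OC)=C\C=C\C(C)=O)[C@H]1C(OC)OC | intermediate
17 | carbinol dienoate | C=C1CC/C=C(\C)CC[C@H](/C(C(=O)OC)=C\C=C\C(C)(C)O)[C@H]1C(OC)OC | intermediate
18 | allylic alcohol | C=C1CC/C=C(\C)CC[C@H](/C(CO)=C\C=C\C(C)(C)O)[C@H]1C(OC)OC | intermediate
19 | acetal-aldehyde | C=C1CC/C=C(\C)CC[C@H](/C(C=O)=C\C=C\C(C)(C)O)[C@H]1C(OC)OC | intermediate
20 | xenibecin | C=C1CC/C=C(\C)CC[C@@H]2/C(=C\C=C\C(C)(C)O)[C@@H](OC)O[C@H](OC)[C@@H]12 | target

**Totals:** 17 steps in total; longest linear sequence 16 steps (from 3, through 4, to 20).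

## Three steps most likely to fail
1. **Step 10 (Grob fragmentation).** It may give the Z alkene, epimerise C12, or eliminate MeOH from the β-methoxy ketone. Fallback: make the Z-cyclononene by RCM (Hoveyda–Grubbs II) of a diene on a pre-built trans-2-oxadecalin, then convert Z to E by AgNO3–silica flow photoisomerisation before adding the side chain.
2. **Step 4 (desymmetrising aldol).** The acetal-substituted enamine may eliminate, or the C4 configuration may come out wrong. Fallback: desymmetrise 6 by ketoreductase reduction to the 3-hydroxy-ketone (the enzyme is fixed by a screen for the required stereoisomer), then close the cyclohexane with a base-mediated aldol on the silyl-protected substrate and separate diastereomers.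
3. **Step 17 (acetalisation).** The conjugated aldehyde may close poorly and the anomeric centres may give a mixture. Fallback: hydrolyse 19 to the dialdehyde (aqueous AcOH), isolate the lactol, and methylate it with Me3O+BF4−/proton sponge, then separate the isomers by HPLC.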